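**Retrosynthetic overview**

1. Target 25 ← methyl ester 24 (SN2 demethylation) ← cyclobutene dienoate 22 by one thermal cascade: conrotatory opening of the cyclobutene C3a–C4=C5–C6, then intramolecular Diels–Alder capture of the released diene by C7=C7a.
2. Enabling feature: the only double bond of the six-membered ring, C4=C5, lies between C3a and C6 and opposite the C7–C7a bond that carries the carboxyl group. C3a, C4, C5 and C6 can therefore be stored as a cyclobutene (bond C3a–C6) and expanded by C7 and C7a, while the chain C1=C2–C3 of the five-membered ring tethers the dienophile to C3a.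
3. 22 ← aldehyde 16 (Still–Gennari Z-olefination, then oxidation/E-Wittig) ← methylcyclobutene 14 ← cyclobutanone 12 (enol triflate, Fe-catalysed methylation) ← cyclobutanone 8 (side chain by Wittig and Horner–Wadsworth–Emmons reactions).
4. 8 ← dichloroketene [2+2] cycloaddition to E-alkene 6 ← methyl (R)-3-hydroxy-2-methylpropanoate 1, the source of C3, the only stereocentre carried into the key step.
5. Ring order: cyclobutane (step 6) → cyclobutene (steps 12–13) → cyclohexene and cyclopentene together (step 20).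

Key step: step 20

Remark: atoms are named with the indene numbering of the target (C1 ethyl-bearing, C3 secondary methyl, C3a/C7a ring fusion, C4 vinylic methyl, C6 dienyl-bearing, C7 carboxyl-bearing).
Remark: the cycloaddition of step 6 is assumed to be only partly face-selective, so 7–16 and 19–22 are carried as a pair of cyclobutane diastereomers with the same cis ring relationship; the SMILES shows the expected major one (the other has both ring centres inverted), and both converge in step 20.
Abbreviations: TBDPS = tert-butyldiphenylsilyl, TBS = tert-butyldimethylsilyl, DMP = Dess–Martin periodinane.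

**Step 1**
Reactants: 1 methyl (R)-3-hydroxy-2-methylpropanoate
Product: 2 methyl (R)-3-(TBDPS-oxy)-2-methylpropanoate
Conditions: TBDPSCl, imidazole, DMF, 25 °C
Reagents that add atoms: tert-butyl(chloro)diphenylsilane CC(C)(C)[Si](Cl)(c1ccccc1)c1ccccc1
Why: Silyl ether formation at the primary alcohol should proceed without touching the stereocentre.

**Step 2**
Reactants: 2 methyl (R)-3-(TBDPS-oxy)-2-methylpropanoate
Product: 3 (R)-3-(TBDPS-oxy)-2-methylpropanal
Conditions: iBu2AlH (DIBAL-H), CH2Cl2, −78 °C; aqueous tartrate work-up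
Reagents that add atoms: none
Why: Partial ester reduction should stop at the tetrahedral aluminate at −78 °C and release the aldehyde on work-up; the crude aldehyde is used at once so that the α-stereocentre is kept.

**Step 3**
Reactants: 3 (R)-3-(TBDPS-oxy)-2-methylpropanal
Product: 4 ethyl (2E,4S)-5-(TBDPS-oxy)-2,4-dimethylpent-2-enoate
Conditions: Ph3P=C(CH3)CO2Et, CH2Cl2, 25 °C
Reagents that add atoms: ethyl 2-(triphenylphosphoranylidene)propanoate CCOC(=O)C(C)=P(c1ccccc1)(c1ccccc1)c1ccccc1
Why: The Wittig reaction of a stabilised α-methyl ylide should give the E-trisubstituted enoate and needs no base that could epimerise the aldehyde.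

**Step 4**
Reactants: 4 ethyl (2E,4S)-5-(TBDPS-oxy)-2,4-dimethylpent-2-enoate
Product: 5 (2E,4S)-5-(TBDPS-oxy)-2,4-dimethylpent-2-en-1-ol
Conditions: iBu2AlH, CH2Cl2, −78 °C
Reagents that add atoms: none
Why: 1,2-Reduction of the enoate by iBu2AlH should give the allylic alcohol with the alkene geometry unchanged.

**Step 5**
Reactants: 5 (2E,4S)-5-(TBDPS-oxy)-2,4-dimethylpent-2-en-1-ol
Product: 6 (2E,4S)-1-(TBS-oxy)-5-(TBDPS-oxy)-2,4-dimethylpent-2-ene
Conditions: TBSCl, imidazole, CH2Cl2, 25 °C
Reagents that add atoms: tert-butyl(chloro)dimethylsilane CC(C)(C)[Si](C)(C)Cl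
Why: Silyl ether formation; a silyl rather than a benzyl-type ether is chosen so that the allylic oxygen is too poor a nucleophile to intercept the ketene of step 6 (zwitterionic ketene-Claisen pathway).

**Step 6**
Reactants: 6 (2E,4S)-1-(TBS-oxy)-5-(TBDPS-oxy)-2,4-dimethylpent-2-ene
Product: 7 2,2-dichloro-3-(TBS-oxymethyl)-3-methyl-4-[(2S)-1-(TBDPS-oxy)propan-2-yl]cyclobutan-1-one (ring methyl cis to the C4 side chain)
Conditions: Cl3CCOCl, Zn(Cu), Et2O/DME, 25 °C, ultrasound
Reagents that add atoms: trichloroacetyl chloride ClC(=O)C(Cl)(Cl)Cl (reacts as dichloroketene O=C=C(Cl)Cl)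
Why: In the ketene–alkene [2+2] cycloaddition the carbonyl carbon should bond to the less substituted alkene carbon and the addition is suprafacial on the alkene, so the E geometry becomes the cis relation of ring methyl and side chain; the allylic stereocentre controls the face only partly (1,3-allylic strain model), which is of no consequence later.

**Step 7**
Reactants: 7 the dichlorocyclobutanone
Product: 8 3-(TBS-oxymethyl)-3-methyl-2-[(2S)-1-(TBDPS-oxy)propan-2-yl]cyclobutan-1-one (2,3-cis)
Conditions: Zn, NH4Cl, MeOH, 25 °C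
Reagents that add atoms: none
Why: Reductive dechlorination of the α,α-dichloroketone through its zinc enolate should leave the ring, both silyl ethers and all stereocentres intact.

**Step 8**
Reactants: 8 the bis-silylated cyclobutanone
Product: 9 3-(hydroxymethyl)-3-methyl-2-[(2S)-1-(TBDPS-oxy)propan-2-yl]cyclobutan-1-one
Conditions: HF·pyridine, pyridine, THF, 0 to 25 °C
Reagents that add atoms: none
Why: Selective desilylation: buffered HF should cleave the primary TBS ether much faster than the TBDPS ether.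

**Step 9**
Reactants: 9 the hydroxymethyl cyclobutanone
Product: 10 1-methyl-3-oxo-2-[(2S)-1-(TBDPS-oxy)propan-2-yl]cyclobutane-1-carbaldehyde
Conditions: DMP, CH2Cl2, 25 °C
Reagents that add atoms: none
Why: Dess–Martin oxidation of the neopentyl alcohol should give an aldehyde that has no α-hydrogen and cannot epimerise.

**Step 10**
Reactants: 10 the keto aldehyde
Product: 11 (2E)-2-methyl-3-{1-methyl-3-oxo-2-[(2S)-1-(TBDPS-oxy)propan-2-yl]cyclobutyl}prop-2-enal
Conditions: Ph3P=C(CH3)CHO, PhMe, 90 °C
Reagents that add atoms: 2-(triphenylphosphoranylidene)propanal CC(C=O)=P(c1ccccc1)(c1ccccc1)c1ccccc1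
Why: The Wittig reaction of the stabilised formyl ylide is E-selective and does not attack ketones; the heat that the hindered aldehyde needs is applied here, before the heat-sensitive cyclobutene exists.

**Step 11**
Reactants: 11 the keto enal
Product: 12 3-methyl-3-[(1E,3E)-2-methyl-4-phenylbuta-1,3-dien-1-yl]-2-[(2S)-1-(TBDPS-oxy)propan-2-yl]cyclobutan-1-one
Conditions: (EtO)2P(O)CH2Ph, KOtBu, THF, 0 °C; then 11, −78 to 0 °C
Reagents that add atoms: diethyl benzylphosphonate CCOP(=O)(Cc1ccccc1)OCC
Why: The Horner–Wadsworth–Emmons reaction of the preformed benzylphosphonate anion should give the E-styryl bond, the aldehyde reacting much faster than the cyclobutanone at low temperature.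

**Step 12**
Reactants: 12 the dienyl cyclobutanone
Product: 13 3-methyl-3-[(1E,3E)-2-methyl-4-phenylbuta-1,3-dien-1-yl]-4-[(2S)-1-(TBDPS-oxy)propan-2-yl]cyclobut-1-en-1-yl trifluoromethanesulfonate
Conditions: KN(SiMe3)2, THF, −78 °C; then PhNTf2
Reagents that add atoms: N-phenylbis(trifluoromethanesulfonimide) O=S(=O)(N(c1ccccc1)S(=O)(=O)C(F)(F)F)C(F)(F)F
Why: Kinetic deprotonation should occur at the α-methylene rather than the substituted α-methine, and O-triflation of that enolate gives the less substituted enol triflate (C4–O, C4=C5).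

**Step 13**
Reactants: 13 the cyclobutenyl triflate
Product: 14 TBDPS ether of (2S)-2-{2,4-dimethyl-4-[(1E,3E)-2-methyl-4-phenylbuta-1,3-dien-1-yl]cyclobut-2-en-1-yl}propan-1-ol
Conditions: MeMgBr, Fe(acac)3 (5 mol %), THF/NMP, −30 to 0 °C
Reagents that add atoms: methylmagnesium bromide C[Mg]Br
Why: Fe-catalysed cross-coupling of an alkenyl triflate with a Grignard reagent should install the C4 methyl group at the position of the triflate without touching the ring stereocentres; from here on the material is kept at or below 40 °C.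

**Step 14**
Reactants: 14 the silylated methylcyclobutene
Product: 15 (2S)-2-{2,4-dimethyl-4-[(1E,3E)-2-methyl-4-phenylbuta-1,3-dien-1-yl]cyclobut-2-en-1-yl}propan-1-ol
Conditions: Bu4NF, THF, 0 to 25 °C
Reagents that add atoms: none
Why: Fluoride-mediated desilylation should free the primary alcohol under conditions that the diene and cyclobutene tolerate.

**Step 15**
Reactants: 15 the cyclobutenyl propanol
Product: 16 (2S)-2-{2,4-dimethyl-4-[(1E,3E)-2-methyl-4-phenylbuta-1,3-dien-1-yl]cyclobut-2-en-1-yl}propanal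
Conditions: DMP, CH2Cl2, 0 °C
Reagents that add atoms: none
Why: Dess–Martin oxidation under near-neutral conditions should give the α-branched aldehyde without epimerisation if it is used directly.

**Step 16**
Reactants: 17 methyl 2-[bis(2,2,2-trifluoroethoxy)phosphoryl]acetate
Product: 18 methyl 2-[bis(2,2,2-trifluoroethoxy)phosphoryl]butanoate (racemic)
Conditions: NaH, THF/DMF, 0 °C; then EtI, 25 °C
Reagents that add atoms: iodoethane CCI
Why: C-Alkylation of the stabilised phosphonoacetate anion (enolate alkylation) should give the α-ethyl reagent for the Z-selective olefination.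

**Step 17**
Reactants: 16 the cyclobutenyl propanal; 18 methyl 2-[bis(2,2,2-trifluoroethoxy)phosphoryl]butanoate
Product: 19 methyl (2Z,4R)-2-ethyl-4-{2,4-dimethyl-4-[(1E,3E)-2-methyl-4-phenylbuta-1,3-dien-1-yl]cyclobut-2-en-1-yl}pent-2-enoate
Conditions: KN(SiMe3)2, 18-crown-6, THF, −78 °C
Reagents that add atoms: none
Why: In the Still–Gennari olefination the electron-poor phosphonate with a dissociated potassium counter-ion should eliminate from the kinetic adduct and give the Z-enoate (ester cis to the chain), the alkene geometry that the five-membered ring needs.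

**Step 18**
Reactants: 19 the Z-enoate
Product: 20 (2Z,4R)-2-ethyl-4-{2,4-dimethyl-4-[(1E,3E)-2-methyl-4-phenylbuta-1,3-dien-1-yl]cyclobut-2-en-1-yl}pent-2-en-1-ol
Conditions: iBu2AlH, CH2Cl2, −78 °C
Reagents that add atoms: none
Why: iBu2AlH reduction of the enoate should give the Z-allylic alcohol without isomerisation.

**Step 19**
Reactants: 20 the Z-allylic alcohol
Product: 22 methyl (2E,4Z,6R)-4-ethyl-2-methyl-6-{2,4-dimethyl-4-[(1E,3E)-2-methyl-4-phenylbuta-1,3-dien-1-yl]cyclobut-2-en-1-yl}hepta-2,4-dienoate, via Z-enal 21 (not isolated)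
Conditions: MnO2, Ph3P=C(CH3)CO2Me, CH2Cl2, 25 °C
Reagents that add atoms: methyl 2-(triphenylphosphoranylidene)propanoate COC(=O)C(C)=P(c1ccccc1)(c1ccccc1)c1ccccc1
Why: In this tandem oxidation–Wittig reaction MnO2 oxidises the allylic alcohol and the stabilised ylide should trap the Z-enal as it forms, giving the E-α-methyl enoate before the enal can isomerise.

**Step 20**
Reactants: 22 the cyclobutene dienoate
Product: 24 methyl (3R,3aS,6S,7R,7aR)-1-ethyl-3,4,6,7-tetramethyl-6-[(1E,3E)-2-methyl-4-phenylbuta-1,3-dien-1-yl]-3a,6,7,7a-tetrahydro-3H-indene-7-carboxylate, via ring-opened hexaenoate 23 (not isolated)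
Conditions: PhMe (0.005 M), BHT (cat.), 130 °C, sealed tube
Reagents that add atoms: none
Why: Heating should trigger the thermally allowed conrotatory 4π electrocyclic opening of the cyclobutene, in which the two large groups that are trans on the ring (the C3a arm and the C6 dienyl) rotate outward and the C6 methyl and H-3a inward, so that the diene C3a=C4–C5=C6 is released s-cis with the one geometry required (closest known type: cyclobutene or benzocyclobutene ring opening with in situ Diels–Alder capture). The hexaenoate 23 should not accumulate, because its C7=C7a dienophile adds across C3a and C6 in a type 1 intramolecular Diels–Alder reaction; this [4+2] closure turns the four-membered ring into the cyclohexene by taking up C7 and C7a, and the three-atom bridge C1=C2–C3 closes the cyclopentene in the same event as the fused ring. C3a and C6 follow from the diene geometry (suprafacial addition puts C3 and the dienyl group cis), and C7 and C7a follow from the E dienophile (ester cis to H-7a). The trans ring fusion and the cis relation of the ester to the dienyl group need the endo orientation of the ester with the bridge anti, which is the usual preference of an E,E-diene/E-dienophile nonatriene array that is activated at its terminus. Facial selectivity comes from C3, the only stereocentre that survives ring opening: its hydrogen eclipses the diene so that the C3 methyl avoids the C4 methyl, which places CH3-3 cis to H-3a as in the target. Both cyclobutene diastereomers of 22 open to the same hexaenoate, so the step is stereoconvergent.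

**Step 21**
Reactants: 24 the methyl ester
Product: 25 zyggomphic acid B
Conditions: NaSEt, DMF, 90 °C; aqueous HCl work-up
Reagents that add atoms: none
Why: SN2 demethylation by thiolate attacks the methyl carbon, so the doubly quaternary surroundings of the ester carbonyl do not matter and no stereocentre is touched.

**Compound list**

1 | methyl (R)-3-hydroxy-2-methylpropanoate | OC[C@@H](C)C(=O)OC | starting material
2 | methyl (R)-3-[(tert-butyldiphenylsilyl)oxy]-2-methylpropanoate | CC(C)(C)[Si](c1ccccc1)(c1ccccc1)OC[C@@H](C)C(=O)OC | intermediate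
3 | (R)-3-[(tert-butyldiphenylsilyl)oxy]-2-methylpropanal | CC(C)(C)[Si](c1ccccc1)(c1ccccc1)OC[C@@H](C)C=O | intermediate
4 | ethyl (2E,4S)-5-[(tert-butyldiphenylsilyl)oxy]-2,4-dimethylpent-2-enoate | CC(C)(C)[Si](c1ccccc1)(c1ccccc1)OC[C@@H](C)/C=C(\C)C(=O)OCC | intermediate
5 | (2E,4S)-5-[(tert-butyldiphenylsilyl)oxy]-2,4-dimethylpent-2-en-1-ol | CC(C)(C)[Si](c1ccccc1)(c1ccccc1)OC[C@@H](C)/C=C(\C)CO | intermediate
6 | (2E,4S)-1-[(tert-butyldimethylsilyl)oxy]-5-[(tert-butyldiphenylsilyl)oxy]-2,4-dimethylpent-2-ene | CC(C)(C)[Si](c1ccccc1)(c1ccccc1)OC[C@@H](C)/C=C(\C)CO[Si](C)(C)C(C)(C)C | intermediate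
7 | 2,2-dichloro-3-{[(tert-butyldimethylsilyl)oxy]methyl}-3-methyl-4-[(2S)-1-[(tert-butyldiphenylsilyl)oxy]propan-2-yl]cyclobutan-1-one, ring methyl cis to the C4 side chain | CC(C)(C)[Si](c1ccccc1)(c1ccccc1)OC[C@@H](C)[C@@H]1C(=O)C(Cl)(Cl)[C@@]1(C)CO[Si](C)(C)C(C)(C)C | intermediate
8 | 3-{[(tert-butyldimethylsilyl)oxy]methyl}-3-methyl-2-[(2S)-1-[(tert-butyldiphenylsilyl)oxy]propan-2-yl]cyclobutan-1-one, 2,3-cis (side chain cis to ring methyl) | CC(C)(C)[Si](c1ccccc1)(c1ccccc1)OC[C@@H](C)[C@@H]1C(=O)C[C@@]1(C)CO[Si](C)(C)C(C)(C)C | intermediate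
9 | 3-(hydroxymethyl)-3-methyl-2-[(2S)-1-[(tert-butyldiphenylsilyl)oxy]propan-2-yl]cyclobutan-1-one, same cis ring relationship | CC(C)(C)[Si](c1ccccc1)(c1ccccc1)OC[C@@H](C)[C@@H]1C(=O)C[C@@]1(C)CO | intermediate
10 | 1-methyl-3-oxo-2-[(2S)-1-[(tert-butyldiphenylsilyl)oxy]propan-2-yl]cyclobutane-1-carbaldehyde, ring methyl cis to the C2 side chain | CC(C)(C)[Si](c1ccccc1)(c1ccccc1)OC[C@@H](C)[C@@H]1C(=O)C[C@@]1(C)C=O | intermediate
11 | (2E)-2-methyl-3-{1-methyl-3-oxo-2-[(2S)-1-[(tert-butyldiphenylsilyl)oxy]propan-2-yl]cyclobutyl}prop-2-enal | CC(C)(C)[Si](c1ccccc1)(c1ccccc1)OC[C@@H](C)[C@@H]1C(=O)C[C@@]1(C)/C=C(\C)C=O | intermediate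
12 | 3-methyl-3-[(1E,3E)-2-methyl-4-phenylbuta-1,3-dien-1-yl]-2-[(2S)-1-[(tert-butyldiphenylsilyl)oxy]propan-2-yl]cyclobutan-1-one, ring methyl cis to the C2 side chain | CC(C)(C)[Si](c1ccccc1)(c1ccccc1)OC[C@@H](C)[C@@H]1C(=O)C[C@@]1(C)/C=C(C)/C=C/c1ccccc1 | intermediate
13 | 3-methyl-3-[(1E,3E)-2-methyl-4-phenylbuta-1,3-dien-1-yl]-4-[(2S)-1-[(tert-butyldiphenylsilyl)oxy]propan-2-yl]cyclobut-1-en-1-yl trifluoromethanesulfonate | CC(C)(C)[Si](c1ccccc1)(c1ccccc1)OC[C@@H](C)[C@@H]1C(OS(=O)(=O)C(F)(F)F)=C[C@@]1(C)/C=C(C)/C=C/c1ccccc1 | intermediate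
14 | tert-butyl{(2S)-2-[2,4-dimethyl-4-((1E,3E)-2-methyl-4-phenylbuta-1,3-dien-1-yl)cyclobut-2-en-1-yl]propoxy}diphenylsilane, C1 side chain cis to the C4 methyl | CC(C)(C)[Si](c1ccccc1)(c1ccccc1)OC[C@@H](C)[C@@H]1C(C)=C[C@@]1(C)/C=C(C)/C=C/c1ccccc1 | intermediate
15 | (2S)-2-{2,4-dimethyl-4-[(1E,3E)-2-methyl-4-phenylbuta-1,3-dien-1-yl]cyclobut-2-en-1-yl}propan-1-ol | OC[C@@H](C)[C@@H]1C(C)=C[C@@]1(C)/C=C(C)/C=C/c1ccccc1 | intermediate
16 | (2S)-2-{2,4-dimethyl-4-[(1E,3E)-2-methyl-4-phenylbuta-1,3-dien-1-yl]cyclobut-2-en-1-yl}propanal | O=C[C@@H](C)[C@@H]1C(C)=C[C@@]1(C)/C=C(C)/C=C/c1ccccc1 | intermediate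
17 | methyl 2-[bis(2,2,2-trifluoroethoxy)phosphoryl]acetate | COC(=O)CP(=O)(OCC(F)(F)F)OCC(F)(F)F | starting material
18 | methyl 2-[bis(2,2,2-trifluoroethoxy)phosphoryl]butanoate (racemic) | CCC(C(=O)OC)P(=O)(OCC(F)(F)F)OCC(F)(F)F | intermediate
19 | methyl (2Z,4R)-2-ethyl-4-{2,4-dimethyl-4-[(1E,3E)-2-methyl-4-phenylbuta-1,3-dien-1-yl]cyclobut-2-en-1-yl}pent-2-enoate | COC(=O)/C(CC)=C\[C@@H](C)[C@@H]1C(C)=C[C@@]1(C)/C=C(C)/C=C/c1ccccc1 | intermediate
20 | (2Z,4R)-2-ethyl-4-{2,4-dimethyl-4-[(1E,3E)-2-methyl-4-phenylbuta-1,3-dien-1-yl]cyclobut-2-en-1-yl}pent-2-en-1-ol | OC/C(CC)=C\[C@@H](C)[C@@H]1C(C)=C[C@@]1(C)/C=C(C)/C=C/c1ccccc1 | intermediate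
21 | (2Z,4R)-2-ethyl-4-{2,4-dimethyl-4-[(1E,3E)-2-methyl-4-phenylbuta-1,3-dien-1-yl]cyclobut-2-en-1-yl}pent-2-enal | O=C/C(CC)=C\[C@@H](C)[C@@H]1C(C)=C[C@@]1(C)/C=C(C)/C=C/c1ccccc1 | intermediate (not isolated)
22 | methyl (2E,4Z,6R)-4-ethyl-2-methyl-6-{2,4-dimethyl-4-[(1E,3E)-2-methyl-4-phenylbuta-1,3-dien-1-yl]cyclobut-2-en-1-yl}hepta-2,4-dienoate | COC(=O)/C(C)=C/C(CC)=C\[C@@H](C)[C@@H]1C(C)=C[C@@]1(C)/C=C(C)/C=C/c1ccccc1 | intermediate
23 | methyl (2E,4Z,6S,7E,9E,11E,13E)-4-ethyl-2,6,8,10,12-pentamethyl-14-phenyltetradeca-2,4,7,9,11,13-hexaenoate | COC(=O)/C(C)=C/C(CC)=C\[C@@H](C)/C=C(C)/C=C(C)/C=C(C)/C=C/c1ccccc1 | intermediate (not isolated)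
24 | methyl (3R,3aS,6S,7R,7aR)-1-ethyl-3,4,6,7-tetramethyl-6-[(1E,3E)-2-methyl-4-phenylbuta-1,3-dien-1-yl]-3a,6,7,7a-tetrahydro-3H-indene-7-carboxylate | CCC1=C[C@@H](C)[C@@H]2C(C)=C[C@](C)(/C=C(C)/C=C/c3ccccc3)[C@](C)(C(=O)OC)[C@@H]12 | intermediate
25 | zyggomphic acid B, (3R,3aS,6S,7R,7aR)-1-ethyl-3,4,6,7-tetramethyl-6-[(1E,3E)-2-methyl-4-phenylbuta-1,3-dien-1-yl]-3a,6,7,7a-tetrahydro-3H-indene-7-carboxylic acid | CCC1=C[C@@H](C)[C@@H]2C(C)=C[C@](C)(/C=C(C)/C=C/c3ccccc3)[C@](C)(C(=O)O)[C@@H]12 | target

**Step count and risks**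

Total step count: 21. Longest linear sequence: 20 steps (steps 1–15 and 17–21, from 1); step 16 prepares reagent 18.

Steps most likely to fail:

1. Step 20 (key cascade). The hot hexaenoate may cyclise with too little endo or facial discrimination at the temperature that ring opening needs, or be lost to hydrogen shifts or oligomerisation before it cyclises. Fallback: ring opening and cycloaddition would be separated. Setting out from 20, ring opening alone (PhMe, 120 °C, BHT; no dienophile is present yet) should give (2Z,4S,5E,7E,9E,11E)-2-ethyl-4,6,8,10-tetramethyl-12-phenyldodeca-2,5,7,9,11-pentaen-1-ol F1. MnO2 (CH2Cl2, 25 °C) should then give the corresponding pentaenal F2, and Wittig reaction with methyl 2-(triphenylphosphoranylidene)propanoate (CH2Cl2, 25 °C) the hexaenoate 23 as an isolated compound. Me2AlCl (CH2Cl2, −78 to −20 °C) would promote the intramolecular Diels–Alder reaction at low temperature, where endo and facial preferences are sharper, and the route is rejoined at 24.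

2. Step 12 (enol triflate). Deprotonation may stray to the substituted α-carbon, or the strained enol triflate may decompose, so that regiocontrol of the ring double bond is lost. Fallback: setting out from 12, condensation with TsNHNH2 (MeOH, 25 °C) should give the 4-methylbenzenesulfonohydrazone of 12 F3. A Shapiro reaction (LiN(iPr)2, THF, −78 to 0 °C; then MeI, −78 °C) would deprotonate the hydrazone at the α-methylene only, expel sulfinate and N2, and methylate the cyclobutenyllithium, coming back to the route at 14 without any triflate.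

3. Step 17 (Z-olefination). Z-selectivity may erode with the α-ethyl phosphonate and a branched aldehyde, or the α-stereocentre of 16 may epimerise under the basic conditions. Fallback: setting out from 16, a Stork–Zhao-type iodo-olefination with the ylide from (1-iodopropyl)triphenylphosphonium iodide and NaN(SiMe3)2 (THF, −78 °C) should give 1-[(2S,3Z)-4-iodohex-3-en-2-yl]-2,4-dimethyl-4-[(1E,3E)-2-methyl-4-phenylbuta-1,3-dien-1-yl]cyclobut-2-ene F4. Suzuki–Miyaura coupling with methyl (E)-2-methyl-3-(4,4,5,5-tetramethyl-1,3,2-dioxaborolan-2-yl)prop-2-enoate (Pd(PPh3)4, aqueous K3PO4, THF, 25 °C) would join the dienoate with retention at both alkenes and come back to the route at 22.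

**Further compounds**

F1 | step 20 | (2Z,4S,5E,7E,9E,11E)-2-ethyl-4,6,8,10-tetramethyl-12-phenyldodeca-2,5,7,9,11-pentaen-1-ol | OC/C(CC)=C\[C@@H](C)/C=C(C)/C=C(C)/C=C(C)/C=C/c1ccccc1
F2 | step 20 | (2Z,4S,5E,7E,9E,11E)-2-ethyl-4,6,8,10-tetramethyl-12-phenyldodeca-2,5,7,9,11-pentaenal | O=C/C(CC)=C\[C@@H](C)/C=C(C)/C=C(C)/C=C(C)/C=C/c1ccccc1
F3 | step 12 | 4-methylbenzenesulfonohydrazone of 12 | CC(C)(C)[Si](c1ccccc1)(c1ccccc1)OC[C@@H](C)[C@@H]1C(=NNS(=O)(=O)c2ccc(C)cc2)C[C@@]1(C)/C=C(C)/C=C/c1ccccc1
F4 | step 17 | 1-[(2S,3Z)-4-iodohex-3-en-2-yl]-2,4-dimethyl-4-[(1E,3E)-2-methyl-4-phenylbuta-1,3-dien-1-yl]cyclobut-2-ene | CC/C(I)=C/[C@@H](C)[C@@H]1C(C)=C[C@@]1(C)/C=C(C)/C=C/c1ccccc1
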